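**Plan**

- Retrosynthesis: cut the C3 ester (alcohol 31 + acid 43), then C9=C10 and C1=C2 in one operation (dienyne 28), then C7–C11 (alkenylmagnesium + α-alkoxy ketone 23), C7–C8 (alkoxyallylboration of aldehyde 19), C10≡C1 (homologation of lactol 14), C5–C6 (lactone alkylation) and C3–C4 (crotylboration).
- Enabling feature (eremophilane numbering): the diene C9=C10–C1=C2 runs across the ring fusion with C10 and C1 as its inner carbons, and rings A and B share quaternary C5. An ethynyl group on C5 (C10≡C1), flanked by a C9 vinyl group and a C2 propenyl group, is therefore a direct precursor of both rings.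
- Forward: the C2–C9 chain is built on a γ-lactone template; one ruthenium cascade closes ring B (C9=C10), then ring A (C1=C2); C8 oxidation and C3 esterification finish.
- Stereochemistry: C3/C4 from a reagent-controlled (Z)-crotylboration; C5 by alkylating the lactone enolate anti to C15; C8 (temporary) from alkoxyallylboration, relayed to C7 by chelation-controlled addition and then oxidised away; C6' of the acid from an Evans methylation.
- C8 stays a carbinol until after the metathesis, so no enolisable 7,8-dione is ever made and the C9 vinyl group remains an electron-rich initiation site.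

Key step: step 17

Remark: the side-chain stereocentre is taken as (6R), as the target SMILES encodes it. (+)-Ipc2BOMe (Ipc = isopinocampheyl, from (−)-α-pinene), 3-(methoxymethoxy)prop-1-ene and dimethyl (1-diazo-2-oxopropyl)phosphonate are treated as purchased reagents. Positions are given in eremophilane numbering (C1–C15); systematic names carry their own locants. TBS = tert-butyldimethylsilyl, MOM = methoxymethyl.

**Route**

Step 1
Reactants: 1 crotonaldehyde; 2 cis-but-2-ene
Product: 4 (3S,4S,5E)-3-methylhepta-1,5-dien-4-ol, via borinate 3 (not isolated)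
Conditions: 2, KOt-Bu, n-BuLi, THF, −78 → −45 °C; (+)-Ipc2BOMe, −78 °C; BF3·OEt2; 1, −78 °C; then NaOH, H2O2, 0 °C → rt
Reagents that add atoms: none
Why: Brown asymmetric crotylboration through a closed chair transition state should give the syn C3/C4 pair from the (Z)-crotyl geometry, and the (−)-α-pinene-derived ligands should direct attack to the Re face of the aldehyde, setting C3 (S) and C4 (S).

Step 2
Reactants: 4 (3S,4S,5E)-3-methylhepta-1,5-dien-4-ol
Product: 6 (3S,4R,5E)-3-methylhept-5-ene-1,4-diol, via bis-boryl adduct 5 (not isolated)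
Conditions: 9-BBN (2.5 equiv), THF, 0 °C → rt; then NaOH, H2O2, 0 °C → rt
Reagents that add atoms: hydrogen peroxide, OO
Why: Hydroboration–oxidation with 9-BBN should react only at the monosubstituted vinyl group, placing boron on the terminal carbon and leaving the (E)-propenyl group and both stereocentres untouched (the C4 descriptor changes only through priorities).

Step 3
Reactants: 6 (3S,4R,5E)-3-methylhept-5-ene-1,4-diol
Product: 8 (4S,5R)-4-methyl-5-[(E)-prop-1-enyl]oxolan-2-one, via lactol 7 (not isolated)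
Conditions: TEMPO (0.2 equiv), PhI(OAc)2 (2.5 equiv), CH2Cl2, rt
Reagents that add atoms: none
Why: TEMPO/PhI(OAc)2 oxidative lactonisation should oxidise the primary alcohol first, trap the aldehyde as the five-membered lactol and oxidise that to the cis-4,5-disubstituted γ-lactone.

Step 4
Reactants: 8 (4S,5R)-4-methyl-5-[(E)-prop-1-enyl]oxolan-2-one
Product: 10 (4S,5S)-3,4-dimethyl-5-[(E)-prop-1-enyl]oxolan-2-one (mixture at C3), via lithium enolate 9 (not isolated)
Conditions: LiN(i-Pr)2 (1.05 equiv), THF, −78 °C; MeI, −78 → −40 °C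
Reagents that add atoms: iodomethane, CI
Why: Lactone enolate alkylation introduces C14 first; the new centre need not be controlled because it is planarised again in step 5.

Step 5
Reactants: 10 (4S,5S)-3,4-dimethyl-5-[(E)-prop-1-enyl]oxolan-2-one; 11 tert-butyl bromoacetate
Product: 13 tert-butyl 2-[(3S,4S,5S)-3,4-dimethyl-2-oxo-5-[(E)-prop-1-enyl]oxolan-3-yl]acetate, via lithium enolate 12 (not isolated)
Conditions: LiN(i-Pr)2 (1.2 equiv), THF/DMPU, −78 °C; 11, −78 → −30 °C
Reagents that add atoms: none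
Why: Alkylation of the trisubstituted lactone enolate should occur on the face opposite the C15 methyl and the cis propenyl group, so the C6–C7 arm enters trans to C15 and quaternary C5 is set with C14 cis to C15.

Step 6
Reactants: 13 tert-butyl 2-[(3S,4S,5S)-3,4-dimethyl-2-oxo-5-[(E)-prop-1-enyl]oxolan-3-yl]acetate
Product: 14 tert-butyl 2-[(3S,4S,5S)-2-hydroxy-3,4-dimethyl-5-[(E)-prop-1-enyl]oxolan-3-yl]acetate (anomers)
Conditions: i-Bu2AlH (1.1 equiv), CH2Cl2, −78 °C; aq. potassium sodium tartrate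
Reagents that add atoms: none
Why: Partial reduction of a γ-lactone with i-Bu2AlH at −78 °C should stop at the aluminium hemiacetal, and the bulkier, less electrophilic tert-butyl ester should be left alone.

Step 7
Reactants: 14 tert-butyl 2-[(3S,4S,5S)-2-hydroxy-3,4-dimethyl-5-[(E)-prop-1-enyl]oxolan-3-yl]acetate
Product: 16 tert-butyl (3S,4S,5S,6E)-3-ethynyl-5-hydroxy-3,4-dimethyloct-6-enoate, via hydroxy aldehyde 15 (not isolated)
Conditions: dimethyl (1-diazo-2-oxopropyl)phosphonate (2 equiv), K2CO3, MeOH, 0 °C → rt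
Reagents that add atoms: dimethyl (1-diazo-2-oxopropyl)phosphonate, CC(=O)C(=[N+]=[N-])P(=O)(OC)OC
Why: Ohira–Bestmann (Seyferth–Gilbert) homologation of the ring-opened lactol should turn the C10 aldehyde, which has no α-hydrogen and cannot epimerise, into the C10≡C1 alkyne and free the C3 hydroxyl.

Step 8
Reactants: 16 tert-butyl (3S,4S,5S,6E)-3-ethynyl-5-hydroxy-3,4-dimethyloct-6-enoate
Product: 17 tert-butyl (3S,4S,5S,6E)-5-[(tert-butyldimethylsilyl)oxy]-3-ethynyl-3,4-dimethyloct-6-enoate
Conditions: TBSOTf (1.3 equiv), 2,6-lutidine, CH2Cl2, −78 °C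
Reagents that add atoms: tert-butyldimethylsilyl trifluoromethanesulfonate, CC(C)(C)[Si](C)(C)OS(=O)(=O)C(F)(F)F
Why: Silylation with the silyl triflate and 2,6-lutidine should protect the hindered secondary C3 alcohol at low temperature without touching the tert-butyl ester.

Step 9
Reactants: 17 tert-butyl (3S,4S,5S,6E)-5-[(tert-butyldimethylsilyl)oxy]-3-ethynyl-3,4-dimethyloct-6-enoate
Product: 18 (3S,4S,5S,6E)-5-[(tert-butyldimethylsilyl)oxy]-3-ethynyl-3,4-dimethyloct-6-en-1-ol
Conditions: LiAlH4, Et2O, 0 °C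
Reagents that add atoms: none
Why: Hydride reduction of the ester should give the primary C7 alcohol; the silyl ether, the isolated alkene and the alkyne are inert at 0 °C.

Step 10
Reactants: 18 (3S,4S,5S,6E)-5-[(tert-butyldimethylsilyl)oxy]-3-ethynyl-3,4-dimethyloct-6-en-1-ol
Product: 19 (3S,4S,5S,6E)-5-[(tert-butyldimethylsilyl)oxy]-3-ethynyl-3,4-dimethyloct-6-enal
Conditions: Dess–Martin periodinane, pyridine, CH2Cl2, 0 °C → rt
Reagents that add atoms: none
Why: Dess–Martin oxidation should give the C7 aldehyde under neutral conditions, with no α-stereocentre at risk.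

Step 11
Reactants: 19 (3S,4S,5S,6E)-5-[(tert-butyldimethylsilyl)oxy]-3-ethynyl-3,4-dimethyloct-6-enal; 20 3-(methoxymethoxy)prop-1-ene
Product: 22 (3S,4S,6S,7S,8S,9E)-8-[(tert-butyldimethylsilyl)oxy]-6-ethynyl-3-(methoxymethoxy)-6,7-dimethylundeca-1,9-dien-4-ol, via borinate 21 (not isolated)
Conditions: 20, s-BuLi, THF, −78 °C; (+)-Ipc2BOMe, −78 °C; BF3·OEt2; 19, −78 °C; then NaOH, H2O2, 0 °C → rt
Reagents that add atoms: none
Why: Brown alkoxyallylboration with the (Z)-γ-alkoxyallylborane should add through a chair transition state to the Re face of the aldehyde, giving the syn C7/C8 mono-protected diol with C8 (S) and the C9 vinyl group in place (C7 is removed in step 12).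

Step 12
Reactants: 22 (3S,4S,6S,7S,8S,9E)-8-[(tert-butyldimethylsilyl)oxy]-6-ethynyl-3-(methoxymethoxy)-6,7-dimethylundeca-1,9-dien-4-ol
Product: 23 (3S,6S,7S,8S,9E)-8-[(tert-butyldimethylsilyl)oxy]-6-ethynyl-3-(methoxymethoxy)-6,7-dimethylundeca-1,9-dien-4-one
Conditions: Dess–Martin periodinane, pyridine, CH2Cl2, 0 °C
Reagents that add atoms: none
Why: Buffered Dess–Martin oxidation should give the C7 ketone with C8 kept as its MOM ether, under conditions mild enough not to move the β,γ-double bond into conjugation.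

Step 13
Reactants: 24 2-bromoprop-2-en-1-ol
Product: 25 2-bromo-3-(methoxymethoxy)prop-1-ene
Conditions: MOMCl, i-Pr2NEt, CH2Cl2, 0 °C → rt
Reagents that add atoms: chloromethyl methyl ether, COCCl
Why: O-Alkylation of the primary alcohol with the chloromethyl ether and a hindered amine base gives the protected C11–C13 building block.

Step 14
Reactants: 23 (3S,6S,7S,8S,9E)-8-[(tert-butyldimethylsilyl)oxy]-6-ethynyl-3-(methoxymethoxy)-6,7-dimethylundeca-1,9-dien-4-one; 25 2-bromo-3-(methoxymethoxy)prop-1-ene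
Product: 26 (3S,4S,6S,7S,8S,9E)-8-[(tert-butyldimethylsilyl)oxy]-6-ethynyl-3-(methoxymethoxy)-4-[3-(methoxymethoxy)prop-1-en-2-yl]-6,7-dimethylundeca-1,9-dien-4-ol
Conditions: 25 (3 equiv), t-BuLi (6 equiv), Et2O, −78 °C; MgBr2·OEt2, −78 → −40 °C; then 23, Et2O, −78 °C; aq. NH4Cl
Reagents that add atoms: none
Why: Chelation-controlled (Cram chelate) addition of the alkenylmagnesium reagent should occur on the face of the magnesium chelate between the C7 carbonyl and the C8 MOM oxygen that carries the C8 hydrogen rather than the vinyl group, setting the tertiary C7 carbinol (S) from the (8S) centre; excess reagent allows for any slow metalation of the terminal alkyne.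

Step 15
Reactants: 26 (3S,4S,6S,7S,8S,9E)-8-[(tert-butyldimethylsilyl)oxy]-6-ethynyl-3-(methoxymethoxy)-4-[3-(methoxymethoxy)prop-1-en-2-yl]-6,7-dimethylundeca-1,9-dien-4-ol
Product: 27 (3S,4S,6S,7S,8S,9E)-8-[(tert-butyldimethylsilyl)oxy]-6-ethynyl-4-(3-hydroxyprop-1-en-2-yl)-6,7-dimethylundeca-1,9-diene-3,4-diol
Conditions: ZnBr2, n-PrSH, CH2Cl2, 0 °C, short reaction time
Reagents that add atoms: none
Why: Lewis acid/thiol cleavage of both MOM ethers is done before the acid-sensitive diene exists; the thiol captures the methoxymethyl cation so no cyclic formal forms, and the hindered C3 silyl ether should survive.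

Step 16
Reactants: 27 (3S,4S,6S,7S,8S,9E)-8-[(tert-butyldimethylsilyl)oxy]-6-ethynyl-4-(3-hydroxyprop-1-en-2-yl)-6,7-dimethylundeca-1,9-diene-3,4-diol
Product: 28 2-[(3S,4S,6S,7S,8S,9E)-8-[(tert-butyldimethylsilyl)oxy]-6-ethynyl-3,4-dihydroxy-6,7-dimethylundeca-1,9-dien-4-yl]prop-2-en-1-yl acetate
Conditions: AcCl (1.1 equiv), 2,4,6-collidine, CH2Cl2, −78 °C
Reagents that add atoms: acetyl chloride, CC(Cl)=O
Why: Acylation with acetyl chloride and collidine at low temperature should select the primary C13 hydroxyl over the secondary C8 hydroxyl (next to a quaternary carbon) and the tertiary C7 hydroxyl.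

Step 17
Reactants: 28 2-[(3S,4S,6S,7S,8S,9E)-8-[(tert-butyldimethylsilyl)oxy]-6-ethynyl-3,4-dihydroxy-6,7-dimethylundeca-1,9-dien-4-yl]prop-2-en-1-yl acetate
Product: 29 2-[(2S,3S,7S,8S,8aS)-7-[(tert-butyldimethylsilyl)oxy]-2,3-dihydroxy-8,8a-dimethyl-1,2,3,7,8,8a-hexahydronaphthalen-2-yl]prop-2-en-1-yl acetate
Conditions: RuCl2(=CHPh)(PCy3)(H2IMes) (second-generation Grubbs catalyst, 10 mol%), CH2Cl2 (0.005 M), 40 °C
Reagents that add atoms: none
Why: Tandem ring-closing dienyne metathesis: the ruthenium alkylidene exchanges onto the monosubstituted C9 vinyl group, the C9 alkylidene adds across the C10≡C1 triple bond and cycloreversion of the ruthenacyclobutene gives ring B with C9=C10 and a vinylcarbene at C1, which closes on the propenyl group to form C1=C2 and releases an ethylidene that leaves as propene on the next turnover. The closest known reaction is the tandem dienyne ring-closing metathesis that gives fused bicyclic 1,3-dienes when both alkene tethers hang from the propargylic carbon. Ring B closes in the six-membered exo mode (C9 onto the proximal alkyne carbon C10) and ring A as a six-membered closure of the exocyclic C1 carbene onto C2; quaternary C5 carries the alkyne and both tethers, so each closure gains from a gem-disubstituent effect. No stereocentre is formed, and C3, C4, C5, C7 and C8 are spectators. The step needs initiation at C9 rather than C2, because a C2 alkylidene would close a five-membered ring on C10; this is secured by the contrast between an unhindered terminal vinyl group next to a free allylic hydroxyl and a 1,2-disubstituted propenyl group flanked by the bulky silyl ether. The 1,1-disubstituted C11=C12 alkene should stay out because it loads slowly and the only ring it could close with the C1 carbene would carry a bridgehead double bond.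

Step 18
Reactants: 29 2-[(2S,3S,7S,8S,8aS)-7-[(tert-butyldimethylsilyl)oxy]-2,3-dihydroxy-8,8a-dimethyl-1,2,3,7,8,8a-hexahydronaphthalen-2-yl]prop-2-en-1-yl acetate
Product: 30 2-[(2S,7S,8S,8aS)-7-[(tert-butyldimethylsilyl)oxy]-2-hydroxy-8,8a-dimethyl-3-oxo-1,2,3,7,8,8a-hexahydronaphthalen-2-yl]prop-2-en-1-yl acetate
Conditions: MnO2 (activated, excess), CH2Cl2, rt
Reagents that add atoms: none
Why: MnO2 oxidation should act only on the dienylic C8 hydroxyl (the C7 hydroxyl is tertiary, C3 is silylated), giving the C8 dienone and erasing the temporary C8 stereocentre.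

Step 19
Reactants: 30 2-[(2S,7S,8S,8aS)-7-[(tert-butyldimethylsilyl)oxy]-2-hydroxy-8,8a-dimethyl-3-oxo-1,2,3,7,8,8a-hexahydronaphthalen-2-yl]prop-2-en-1-yl acetate
Product: 31 2-[(2S,7S,8S,8aS)-2,7-dihydroxy-8,8a-dimethyl-3-oxo-1,2,3,7,8,8a-hexahydronaphthalen-2-yl]prop-2-en-1-yl acetate
Conditions: HF·pyridine, pyridine, THF, 0 °C → rt
Reagents that add atoms: none
Why: Buffered fluoride desilylation should free the C3 hydroxyl without touching the acetate or the α-ketol, and the electron-poor dienone no longer ionises easily at C3.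

Step 20
Reactants: 32 (R)-4-benzyloxazolidin-2-one; 33 butanoyl chloride
Product: 34 (R)-4-benzyl-3-butanoyloxazolidin-2-one
Conditions: n-BuLi, THF, −78 °C; then 33, −78 → 0 °C
Reagents that add atoms: none
Why: N-Acylation of the lithiated oxazolidinone gives the imide needed for the auxiliary-controlled alkylation.

Step 21
Reactants: 34 (R)-4-benzyl-3-butanoyloxazolidin-2-one
Product: 36 (R)-4-benzyl-3-[(R)-2-methylbutanoyl]oxazolidin-2-one, via sodium enolate 35 (not isolated)
Conditions: NaN(SiMe3)2, THF, −78 °C; MeI, −78 °C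
Reagents that add atoms: iodomethane, CI
Why: Evans asymmetric alkylation: the chelated (Z)-enolate should be methylated on the face opposite the benzyl group of the (R)-auxiliary, setting the (R) centre that becomes C6' of the side chain.

Step 22
Reactants: 36 (R)-4-benzyl-3-[(R)-2-methylbutanoyl]oxazolidin-2-one
Product: 37 (R)-2-methylbutan-1-ol
Conditions: LiBH4, THF, 0 °C → rt
Reagents that add atoms: none
Why: Reductive cleavage of the imide should give the primary alcohol and return the auxiliary without enolising the stereocentre.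

Step 23
Reactants: 37 (R)-2-methylbutan-1-ol
Product: 39 ethyl (2E,4R)-2,4-dimethylhex-2-enoate, via aldehyde 38 (not isolated)
Conditions: TEMPO (0.1 equiv), PhI(OAc)2 (1.1 equiv), CH2Cl2, rt; then Ph3P=C(Me)CO2Et, rt → 40 °C
Reagents that add atoms: ethyl 2-(triphenylphosphoranylidene)propanoate, CCOC(=O)C(C)=P(c1ccccc1)(c1ccccc1)c1ccccc1
Why: One-pot TEMPO oxidation and Wittig olefination should trap the volatile, epimerisable α-branched aldehyde with the stabilised ylide as the (E)-trisubstituted enoate.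

Step 24
Reactants: 39 ethyl (2E,4R)-2,4-dimethylhex-2-enoate
Product: 40 (2E,4R)-2,4-dimethylhex-2-en-1-ol
Conditions: i-Bu2AlH (2.2 equiv), CH2Cl2, −78 °C
Reagents that add atoms: none
Why: 1,2-Reduction of the enoate with i-Bu2AlH should give the allylic alcohol without conjugate reduction.

Step 25
Reactants: 40 (2E,4R)-2,4-dimethylhex-2-en-1-ol
Product: 42 ethyl (2E,4E,6R)-4,6-dimethylocta-2,4-dienoate, via enal 41 (not isolated)
Conditions: MnO2, Ph3P=CHCO2Et, CH2Cl2, rt
Reagents that add atoms: ethyl (triphenylphosphoranylidene)acetate, CCOC(=O)C=P(c1ccccc1)(c1ccccc1)c1ccccc1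
Why: Tandem allylic oxidation and Wittig olefination should convert the alcohol through the enal into the (2E,4E)-dienoate, the stabilised ylide giving the (E)-disubstituted alkene.

Step 26
Reactants: 42 ethyl (2E,4E,6R)-4,6-dimethylocta-2,4-dienoate
Product: 43 (2E,4E,6R)-4,6-dimethylocta-2,4-dienoic acid
Conditions: LiOH, THF/MeOH/H2O, rt; then 1 M HCl
Reagents that add atoms: lithium hydroxide, [Li+].[OH-]
Why: Saponification of the ethyl ester; the γ-stereocentre is remote from the carboxylate and not at risk.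

Step 27
Reactants: 31 2-[(2S,7S,8S,8aS)-2,7-dihydroxy-8,8a-dimethyl-3-oxo-1,2,3,7,8,8a-hexahydronaphthalen-2-yl]prop-2-en-1-yl acetate; 43 (2E,4E,6R)-4,6-dimethylocta-2,4-dienoic acid
Product: 45 (1S,2S,7S,8aS)-7-[3-(acetyloxy)prop-1-en-2-yl]-7-hydroxy-1,8a-dimethyl-6-oxo-1,2,6,7,8,8a-hexahydronaphthalen-2-yl (2E,4E,6R)-4,6-dimethylocta-2,4-dienoate, via mixed anhydride 44 (not isolated)
Conditions: 43, 2,4,6-trichlorobenzoyl chloride, Et3N, toluene, rt; then 31, DMAP, rt
Reagents that add atoms: none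
Why: Yamaguchi esterification through the mixed anhydride and DMAP should acylate the secondary allylic C3 hydroxyl and leave the tertiary α-ketol hydroxyl free, with no stereocentre or alkene geometry disturbed.

**Compound list**

1 | crotonaldehyde, (E)-but-2-enal | C/C=C/C=O | starting material
2 | cis-but-2-ene | C/C=C\C | starting material
3 | O-diisopinocampheylboryl derivative (borinate) of 4 | C/C=C/[C@H](OB([C@H]1C[C@H]2C[C@@H]([C@@H]1C)C2(C)C)[C@H]1C[C@H]2C[C@@H]([C@@H]1C)C2(C)C)[C@@H](C)C=C | intermediate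
4 | (3S,4S,5E)-3-methylhepta-1,5-dien-4-ol | C/C=C/[C@H](O)[C@@H](C)C=C | intermediate
5 | adduct of 4 carrying 9-borabicyclo[3.3.1]nonan-9-yl groups on C1 and on the C4 oxygen | C/C=C/[C@H](OB1C2CCCC1CCC2)[C@@H](C)CCB1C2CCCC1CCC2 | intermediate
6 | (3S,4R,5E)-3-methylhept-5-ene-1,4-diol | C/C=C/[C@H](O)[C@@H](C)CCO | intermediate
7 | (4S,5R)-4-methyl-5-[(E)-prop-1-enyl]oxolan-2-ol (lactol, anomers) | C/C=C/[C@@H]1OC(O)C[C@@H]1C | intermediate
8 | (4S,5R)-4-methyl-5-[(E)-prop-1-enyl]oxolan-2-one (cis lactone) | C/C=C/[C@@H]1OC(=O)C[C@@H]1C | intermediate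
9 | lithium enolate of 8 | C/C=C/[C@@H]1OC(O[Li])=C[C@@H]1C | intermediate
10 | (4S,5S)-3,4-dimethyl-5-[(E)-prop-1-enyl]oxolan-2-one (mixture at C3) | C/C=C/[C@@H]1OC(=O)C(C)[C@@H]1C | intermediate
11 | tert-butyl bromoacetate | CC(C)(C)OC(=O)CBr | starting material
12 | lithium enolate of 10 | C/C=C/[C@@H]1OC(O[Li])=C(C)[C@@H]1C | intermediate
13 | tert-butyl 2-[(3S,4S,5S)-3,4-dimethyl-2-oxo-5-[(E)-prop-1-enyl]oxolan-3-yl]acetate | C/C=C/[C@@H]1OC(=O)[C@@](C)(CC(=O)OC(C)(C)C)[C@@H]1C | intermediate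
14 | tert-butyl 2-[(3S,4S,5S)-2-hydroxy-3,4-dimethyl-5-[(E)-prop-1-enyl]oxolan-3-yl]acetate (lactol, anomers) | C/C=C/[C@@H]1OC(O)[C@@](C)(CC(=O)OC(C)(C)C)[C@@H]1C | intermediate
15 | tert-butyl (3S,4S,5S,6E)-3-formyl-5-hydroxy-3,4-dimethyloct-6-enoate (open form of 14) | C/C=C/[C@H](O)[C@@H](C)[C@@](C)(C=O)CC(=O)OC(C)(C)C | intermediate
16 | tert-butyl (3S,4S,5S,6E)-3-ethynyl-5-hydroxy-3,4-dimethyloct-6-enoate | C/C=C/[C@H](O)[C@@H](C)[C@@](C)(C#C)CC(=O)OC(C)(C)C | intermediate
17 | tert-butyl (3S,4S,5S,6E)-5-[(tert-butyldimethylsilyl)oxy]-3-ethynyl-3,4-dimethyloct-6-enoate | C/C=C/[C@H](O[Si](C)(C)C(C)(C)C)[C@@H](C)[C@@](C)(C#C)CC(=O)OC(C)(C)C | intermediate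
18 | (3S,4S,5S,6E)-5-[(tert-butyldimethylsilyl)oxy]-3-ethynyl-3,4-dimethyloct-6-en-1-ol | C/C=C/[C@H](O[Si](C)(C)C(C)(C)C)[C@@H](C)[C@@](C)(C#C)CCO | intermediate
19 | (3S,4S,5S,6E)-5-[(tert-butyldimethylsilyl)oxy]-3-ethynyl-3,4-dimethyloct-6-enal | C/C=C/[C@H](O[Si](C)(C)C(C)(C)C)[C@@H](C)[C@@](C)(C#C)CC=O | intermediate
20 | 3-(methoxymethoxy)prop-1-ene (allyl MOM ether) | C=CCOCOC | starting material
21 | O-diisopinocampheylboryl derivative (borinate) of 22 | C/C=C/[C@H](O[Si](C)(C)C(C)(C)C)[C@@H](C)[C@@](C)(C#C)C[C@H](OB([C@H]1C[C@H]2C[C@@H]([C@@H]1C)C2(C)C)[C@H]1C[C@H]2C[C@@H]([C@@H]1C)C2(C)C)[C@@H](OCOC)C=C | intermediate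
22 | (3S,4S,6S,7S,8S,9E)-8-[(tert-butyldimethylsilyl)oxy]-6-ethynyl-3-(methoxymethoxy)-6,7-dimethylundeca-1,9-dien-4-ol | C/C=C/[C@H](O[Si](C)(C)C(C)(C)C)[C@@H](C)[C@@](C)(C#C)C[C@H](O)[C@@H](OCOC)C=C | intermediate
23 | (3S,6S,7S,8S,9E)-8-[(tert-butyldimethylsilyl)oxy]-6-ethynyl-3-(methoxymethoxy)-6,7-dimethylundeca-1,9-dien-4-one | C/C=C/[C@H](O[Si](C)(C)C(C)(C)C)[C@@H](C)[C@@](C)(C#C)CC(=O)[C@@H](OCOC)C=C | intermediate
24 | 2-bromoprop-2-en-1-ol | C=C(Br)CO | starting material
25 | 2-bromo-3-(methoxymethoxy)prop-1-ene | C=C(Br)COCOC | intermediate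
26 | (3S,4S,6S,7S,8S,9E)-8-[(tert-butyldimethylsilyl)oxy]-6-ethynyl-3-(methoxymethoxy)-4-[3-(methoxymethoxy)prop-1-en-2-yl]-6,7-dimethylundeca-1,9-dien-4-ol | C/C=C/[C@H](O[Si](C)(C)C(C)(C)C)[C@@H](C)[C@@](C)(C#C)C[C@](O)(C(=C)COCOC)[C@@H](OCOC)C=C | intermediate
27 | (3S,4S,6S,7S,8S,9E)-8-[(tert-butyldimethylsilyl)oxy]-6-ethynyl-4-(3-hydroxyprop-1-en-2-yl)-6,7-dimethylundeca-1,9-diene-3,4-diol | C/C=C/[C@H](O[Si](C)(C)C(C)(C)C)[C@@H](C)[C@@](C)(C#C)C[C@](O)(C(=C)CO)[C@@H](O)C=C | intermediate
28 | 2-[(3S,4S,6S,7S,8S,9E)-8-[(tert-butyldimethylsilyl)oxy]-6-ethynyl-3,4-dihydroxy-6,7-dimethylundeca-1,9-dien-4-yl]prop-2-en-1-yl acetate (dienyne; C3 OTBS, C7/C8 diol, C13 OAc) | C/C=C/[C@H](O[Si](C)(C)C(C)(C)C)[C@@H](C)[C@@](C)(C#C)C[C@](O)(C(=C)COC(C)=O)[C@@H](O)C=C | intermediate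
29 | 2-[(2S,3S,7S,8S,8aS)-7-[(tert-butyldimethylsilyl)oxy]-2,3-dihydroxy-8,8a-dimethyl-1,2,3,7,8,8a-hexahydronaphthalen-2-yl]prop-2-en-1-yl acetate (bicyclic diene) | C=C(COC(C)=O)[C@@]1(O)C[C@]2(C)C(=C[C@@H]1O)C=C[C@H](O[Si](C)(C)C(C)(C)C)[C@H]2C | intermediate
30 | 2-[(2S,7S,8S,8aS)-7-[(tert-butyldimethylsilyl)oxy]-2-hydroxy-8,8a-dimethyl-3-oxo-1,2,3,7,8,8a-hexahydronaphthalen-2-yl]prop-2-en-1-yl acetate | C=C(COC(C)=O)[C@@]1(O)C[C@]2(C)C(=CC1=O)C=C[C@H](O[Si](C)(C)C(C)(C)C)[C@H]2C | intermediate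
31 | 2-[(2S,7S,8S,8aS)-2,7-dihydroxy-8,8a-dimethyl-3-oxo-1,2,3,7,8,8a-hexahydronaphthalen-2-yl]prop-2-en-1-yl acetate | C=C(COC(C)=O)[C@@]1(O)C[C@]2(C)C(=CC1=O)C=C[C@H](O)[C@H]2C | intermediate
32 | (R)-4-benzyloxazolidin-2-one | O=C1N[C@H](Cc2ccccc2)CO1 | starting material
33 | butanoyl chloride | CCCC(Cl)=O | starting material
34 | (R)-4-benzyl-3-butanoyloxazolidin-2-one | CCCC(=O)N1[C@H](Cc2ccccc2)COC1=O | intermediate
35 | sodium (Z)-enolate of 34 | CC/C=C(\O[Na])N1[C@H](Cc2ccccc2)COC1=O | intermediate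
36 | (R)-4-benzyl-3-[(R)-2-methylbutanoyl]oxazolidin-2-one | CC[C@@H](C)C(=O)N1[C@H](Cc2ccccc2)COC1=O | intermediate
37 | (R)-2-methylbutan-1-ol | OC[C@H](C)CC | intermediate
38 | (R)-2-methylbutanal | O=C[C@H](C)CC | intermediate
39 | ethyl (2E,4R)-2,4-dimethylhex-2-enoate | CCOC(=O)/C(C)=C/[C@H](C)CC | intermediate
40 | (2E,4R)-2,4-dimethylhex-2-en-1-ol | OC/C(C)=C/[C@H](C)CC | intermediate
41 | (2E,4R)-2,4-dimethylhex-2-enal | O=C/C(C)=C/[C@H](C)CC | intermediate
42 | ethyl (2E,4E,6R)-4,6-dimethylocta-2,4-dienoate | CCOC(=O)/C=C/C(C)=C/[C@H](C)CC | intermediate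
43 | (2E,4E,6R)-4,6-dimethylocta-2,4-dienoic acid | OC(=O)/C=C/C(C)=C/[C@H](C)CC | intermediate
44 | mixed anhydride of 43 with 2,4,6-trichlorobenzoic acid | O=C(OC(=O)c1c(Cl)cc(Cl)cc1Cl)/C=C/C(C)=C/[C@H](C)CC | intermediate
45 | (1S,2S,7S,8aS)-7-[3-(acetyloxy)prop-1-en-2-yl]-7-hydroxy-1,8a-dimethyl-6-oxo-1,2,6,7,8,8a-hexahydronaphthalen-2-yl (2E,4E,6R)-4,6-dimethylocta-2,4-dienoate (CNP0160850.1) | C=C(COC(C)=O)[C@@]1(O)C[C@]2(C)C(=CC1=O)C=C[C@H](OC(=O)/C=C/C(C)=C/[C@H](C)CC)[C@H]2C | target

**Step count**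

Total: 27 steps. Longest linear sequence: 19 steps (steps 1–12, 14–19 and 27, from crotonaldehyde); step 13 and steps 20–26 are side branches.

**Steps most likely to fail, with fallbacks**

1. Step 17 (cascade metathesis). The ruthenium carbene may be consumed at the terminal alkyne, or the cascade may stop after ring B because the C1 carbene does not engage the hindered propenyl group; either leads to oligomers or to a monocyclic triene. The fallback sets out from 28 and separates the alkyne step from the ring closures. Enyne cross-metathesis with ethene (RuCl2(=CHPh)(PCy3)(H2IMes), ethene 1 atm, CH2Cl2, rt) should convert the ethynyl group into a 2-substituted buta-1,3-diene, the tetraene F1. Two ordinary six-membered diene ring closures (second-generation Hoveyda–Grubbs catalyst RuCl2(=CH-C6H4-2-O-i-Pr)(H2IMes), toluene, 80 °C) should then form C9=C10 from the C9 vinyl group and the C10 methylene, and C1=C2 from the C1 vinyl group and the propenyl group. The route is rejoined at 29.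

2. Step 14 (addition to the C7 ketone). Incomplete chelation would erode facial selectivity at C7, and enolisation of the β,γ-unsaturated ketone would return starting material or move the double bond. The fallback sets out from 22 and replaces acyclic chelation control by cyclic control. The same dienyne metathesis applied to 22 should give the bicyclic C7 alcohol with the C8 MOM ether, the hydroxy ether F2. Dess–Martin oxidation gives the ring ketone F3. The alkenylcerium reagent from 25 (t-BuLi, then CeCl3, THF, −78 °C) should add from the face opposite the axial C14 methyl and the C8 ether, both of which lie on the same side, to give the bis-MOM adduct F4. ZnBr2/n-PrSH then gives the triol F5, and selective acetylation (AcCl, 2,4,6-collidine, −78 °C) returns to the route at 29.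

3. Step 7 (alkyne from the lactol). Ring-opening of the lactol to the hindered α-quaternary aldehyde may be too slow for the weakly nucleophilic diazophosphonate anion, and prolonged basic methanol could start transesterification of the tert-butyl ester by the C3 hydroxyl. The fallback sets out from 14 and builds the alkyne in two stages with a more reactive ylide. Wittig chloromethylenation ((chloromethyl)triphenylphosphonium chloride, NaN(SiMe3)2, THF, −78 °C → rt) gives the hydroxy chloroalkene F6 as an E/Z mixture. Silylation (TBSOTf, 2,6-lutidine) gives the silyl ether F7. Dehydrochlorination with excess LiN(i-Pr)2 (THF, −78 → −20 °C; the ester enolate is reprotonated on quench) returns to the route at 17.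

**Further compounds**

F1 | step 17 | 2-[(3S,4S,6S,7S,8S,9E)-6-(buta-1,3-dien-2-yl)-8-[(tert-butyldimethylsilyl)oxy]-3,4-dihydroxy-6,7-dimethylundeca-1,9-dien-4-yl]prop-2-en-1-yl acetate (tetraene) | C/C=C/[C@H](O[Si](C)(C)C(C)(C)C)[C@@H](C)[C@@](C)(C(=C)C=C)C[C@](O)(C(=C)COC(C)=O)[C@@H](O)C=C
F2 | step 14 | (2S,3S,7S,8S,8aS)-7-[(tert-butyldimethylsilyl)oxy]-3-(methoxymethoxy)-8,8a-dimethyl-1,2,3,7,8,8a-hexahydronaphthalen-2-ol | O[C@H]1C[C@]2(C)C(=C[C@@H]1OCOC)C=C[C@H](O[Si](C)(C)C(C)(C)C)[C@H]2C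
F3 | step 14 | (3S,7S,8S,8aS)-7-[(tert-butyldimethylsilyl)oxy]-3-(methoxymethoxy)-8,8a-dimethyl-3,7,8,8a-tetrahydronaphthalen-2(1H)-one | O=C1C[C@]2(C)C(=C[C@@H]1OCOC)C=C[C@H](O[Si](C)(C)C(C)(C)C)[C@H]2C
F4 | step 14 | (2S,3S,7S,8S,8aS)-7-[(tert-butyldimethylsilyl)oxy]-3-(methoxymethoxy)-2-[3-(methoxymethoxy)prop-1-en-2-yl]-8,8a-dimethyl-1,2,3,7,8,8a-hexahydronaphthalen-2-ol | C=C(COCOC)[C@@]1(O)C[C@]2(C)C(=C[C@@H]1OCOC)C=C[C@H](O[Si](C)(C)C(C)(C)C)[C@H]2C
F5 | step 14 | (2S,3S,7S,8S,8aS)-7-[(tert-butyldimethylsilyl)oxy]-2-(3-hydroxyprop-1-en-2-yl)-8,8a-dimethyl-1,2,3,7,8,8a-hexahydronaphthalene-2,3-diol | C=C(CO)[C@@]1(O)C[C@]2(C)C(=C[C@@H]1O)C=C[C@H](O[Si](C)(C)C(C)(C)C)[C@H]2C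
F6 | step 7 | tert-butyl (3S,4S,5S,6E)-3-(2-chloroethenyl)-5-hydroxy-3,4-dimethyloct-6-enoate (E/Z mixture at the chloroalkene) | C/C=C/[C@H](O)[C@@H](C)[C@@](C)(C=CCl)CC(=O)OC(C)(C)C
F7 | step 7 | tert-butyl (3S,4S,5S,6E)-5-[(tert-butyldimethylsilyl)oxy]-3-(2-chloroethenyl)-3,4-dimethyloct-6-enoate (E/Z mixture at the chloroalkene) | C/C=C/[C@H](O[Si](C)(C)C(C)(C)C)[C@@H](C)[C@@](C)(C=CCl)CC(=O)OC(C)(C)C
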